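## Retrosynthetic overview

1. Militarinone A (21) ⇐ N-deoxy pyridone 19 by a last-step N–O bond formation (new reaction); 19 ⇐ acylpyridine 18 carrying only fluoride-labile groups.
2. 18 ⇐ C3–acyl bond: C3-lithiated pyridine carbinol 16 + trienyl Weinreb amide 11; 16 ⇐ C5–C1′ bond: 5-lithio-2,4-dialkoxypyridine + 4-silyloxycyclohexanone.
3. 11 ⇐ enal 8 (four-carbon Horner–Wadsworth–Emmons, then amidation) ⇐ ester 5 (reduction/Wittig) ⇐ hemiester 2 (acid → ethyl).
4. 2 ⇐ meso-2,4-dimethylglutaric anhydride 1 by cinchona-alkaloid-catalysed desymmetrising methanolysis, the only asymmetric step (fixes C8 and C10).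
5. Rings: none is built. Ring B (cyclohexane) is joined to ring A (pyridine) in step 9; ring A is unveiled as the 2-pyridone in step 11 and N-hydroxylated in step 12.

Assumption: the side chain is numbered C1 (ketone carbon) to C12 and ring A as N1, C2(=O), C3 (acyl), C4 (OH), C5 (cyclohexyl), C6; the SMILES is read as (8R,10R) with syn methyl groups and a cis-1,4-diol on ring B (pyridone trans to the secondary OH).

Assumption: the catalyst meant in step 1 is the pseudoenantiomer observed to deliver methanol to the carbonyl next to the (R)-carbon of 1; nothing else changes with that choice.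

## Route

Step 1
Reactants: 1 meso-2,4-dimethylglutaric anhydride
Product: 2 (2S,4R)-5-methoxy-2,4-dimethyl-5-oxopentanoic acid
Conditions: hydroquinidine or hydroquinine anthraquinone-1,4-diyl diether [(DHQD)2AQN or (DHQ)2AQN] (20 mol %, whichever pseudoenantiomer delivers the 2S,4R hemiester), MeOH (10 equiv), Et2O, −30 °C, 72–96 h
Reagents that add atoms: methanol, CO
Why: Cinchona-alkaloid (general-base) catalysed desymmetrising alcoholysis of an achiral cyclic meso-anhydride, in which the catalyst selects one of the two enantiotopic carbonyl groups and so fixes the absolute configuration at both methyl-bearing carbons (future C8 and C10) while their syn relationship comes from the ring (≥90% ee expected, raised by crystallising the dicyclohexylammonium salt).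

Step 2
Reactants: 2 (2S,4R)-5-methoxy-2,4-dimethyl-5-oxopentanoic acid
Product: 3 methyl (2R,4S)-5-hydroxy-2,4-dimethylpentanoate
Conditions: BH3·SMe2 (1.2 equiv), THF, −10 → 20 °C; then MeOH
Reagents that add atoms: none
Why: Chemoselective borane reduction of a carboxylic acid beside a methyl ester (acyloxyborane pathway) touches no stereocenter, and the crude hydroxy ester is used at once to avoid lactonisation.

Step 3
Reactants: 3 methyl (2R,4S)-5-hydroxy-2,4-dimethylpentanoate
Product: 4 methyl (2R,4S)-2,4-dimethyl-5-[(4-methylbenzenesulfonyl)oxy]pentanoate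
Conditions: TsCl, Et3N, 4-(dimethylamino)pyridine (cat.), CH2Cl2, 0 °C
Reagents that add atoms: 4-toluenesulfonyl chloride, Cc1ccc(cc1)S(=O)(=O)Cl
Why: Standard O-sulfonylation of the primary alcohol under mild base, which activates C11 and blocks lactonisation.

Step 4
Reactants: 4 methyl (2R,4S)-2,4-dimethyl-5-[(4-methylbenzenesulfonyl)oxy]pentanoate
Product: 5 methyl (2R,4R)-2,4-dimethylhexanoate
Conditions: Me2CuLi (3 equiv, from MeLi and CuBr·SMe2), Et2O, −40 → 0 °C
Reagents that add atoms: lithium dimethylcuprate, [Li+].C[Cu-]C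
Why: Gilman cuprate SN2 substitution of the primary tosylate installs C12 while the ester is inert to the cuprate at this temperature; no stereocenter reacts (the descriptor at C4 becomes R only through the change in CIP priorities).

Step 5
Reactants: 5 methyl (2R,4R)-2,4-dimethylhexanoate; 6 2-(triphenylphosphoranylidene)propanal
Product: 8 (2E,4R,6R)-2,4,6-trimethyloct-2-enal, via aldehyde 7 (not isolated)
Conditions: i-Bu2AlH (1.05 equiv), CH2Cl2, −78 °C, 1 h; then 6 (2 equiv), −78 → 40 °C, 24 h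
Reagents that add atoms: none
Why: Partial ester reduction gives the aluminium hemiacetal, which on warming releases aldehyde 7 that is trapped in the flask by the stabilised ylide (E-selective Wittig olefination), so the epimerisable α-methyl aldehyde is never handled.

Step 6
Reactants: 8 (2E,4R,6R)-2,4,6-trimethyloct-2-enal; 9 triethyl 4-phosphonocrotonate
Product: 10 ethyl (2E,4E,6E,8R,10R)-6,8,10-trimethyldodeca-2,4,6-trienoate
Conditions: 9 (1.3 equiv), LiN(SiMe3)2 (1.25 equiv), THF, −78 → 0 °C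
Reagents that add atoms: none
Why: Vinylogous Horner–Wadsworth–Emmons olefination with the preformed phosphonate anion (no free base, so the γ-stereocenter C8 is not deprotonated) adds C2–C5 and gives the all-E triene.

Step 7
Reactants: 10 ethyl (2E,4E,6E,8R,10R)-6,8,10-trimethyldodeca-2,4,6-trienoate
Product: 11 (2E,4E,6E,8R,10R)-N-methoxy-N,6,8,10-tetramethyldodeca-2,4,6-trienamide
Conditions: MeNH(OMe)·HCl (2 equiv), i-PrMgCl (4 equiv), THF, −20 → 0 °C
Reagents that add atoms: N,O-dimethylhydroxylamine hydrochloride, CNOC.Cl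
Why: Direct ester-to-Weinreb-amide aminolysis by the chloromagnesium amide, which attacks the ester carbonyl faster than it adds in conjugate fashion.

Step 8
Reactants: 12 5-bromo-2,4-dichloropyridine
Product: 13 5-bromo-2,4-bis[2-(trimethylsilyl)ethoxy]pyridine
Conditions: Me3SiCH2CH2OH (2.5 equiv), NaH (2.6 equiv), DMF, 0 → 70 °C
Reagents that add atoms: 2-(trimethylsilyl)ethanol, C[Si](C)(C)CCO
Why: Two-fold nucleophilic aromatic substitution (SNAr) at the nitrogen-activated 2- and 4-positions leaves the C5 bromide untouched and masks both pyridone oxygens as fluoride-labile ethers.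

Step 9
Reactants: 13 5-bromo-2,4-bis[2-(trimethylsilyl)ethoxy]pyridine; 14 4-[(tert-butyldimethylsilyl)oxy]cyclohexan-1-one
Product: 16 5-[cis-4-(tert-butyldimethylsilyloxy)-1-hydroxycyclohexyl]-2,4-bis[2-(trimethylsilyl)ethoxy]pyridine (tertiary OH cis to OTBS), via aryllithium 15 (not isolated)
Conditions: n-BuLi (1.05 equiv), THF, −78 °C, 20 min; then 14 (1.2 equiv), −78 → −40 °C; aq. NH4Cl; chromatography
Reagents that add atoms: none
Why: Bromine–lithium exchange followed by 1,2-addition to the ketone, in which the ortho-alkoxy aryllithium attacks the chair with equatorial OTBS from the equatorial direction, so the pyridyl group ends equatorial and trans to OTBS and the new tertiary OH axial and cis to it (about 3:1 expected, separable), which is the cis-1,4-diol of the target.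

Step 10
Reactants: 16 5-[cis-4-(tert-butyldimethylsilyloxy)-1-hydroxycyclohexyl]-2,4-bis[2-(trimethylsilyl)ethoxy]pyridine; 11 (2E,4E,6E,8R,10R)-N-methoxy-N,6,8,10-tetramethyldodeca-2,4,6-trienamide
Product: 18 (2E,4E,6E,8R,10R)-1-{5-[cis-4-(tert-butyldimethylsilyloxy)-1-hydroxycyclohexyl]-2,4-bis[2-(trimethylsilyl)ethoxy]pyridin-3-yl}-6,8,10-trimethyldodeca-2,4,6-trien-1-one, via dilithio species 17 (not isolated)
Conditions: n-BuLi (2.2 equiv), THF, −78 → −20 °C, 1 h; then 11 (0.8 equiv), −78 → 0 °C; aq. NH4Cl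
Reagents that add atoms: none
Why: After O–H deprotonation, directed ortho-metalation takes place at C3 between the two alkoxy groups, and acylation by the Weinreb amide through its stable chelate gives the trienyl ketone without over-addition.

Step 11
Reactants: 18 (2E,4E,6E,8R,10R)-1-{5-[cis-4-(tert-butyldimethylsilyloxy)-1-hydroxycyclohexyl]-2,4-bis[2-(trimethylsilyl)ethoxy]pyridin-3-yl}-6,8,10-trimethyldodeca-2,4,6-trien-1-one
Product: 19 N-deoxymilitarinone A
Conditions: Bu4NF (6 equiv), THF, 0 → 45 °C; aq. NH4Cl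
Reagents that add atoms: none
Why: Fluoride-induced fragmentation of both 2-(trimethylsilyl)ethyl ethers (loss of ethylene) and Si–O cleavage of the TBS ether unveil the 4-hydroxy-2-pyridone and the secondary alcohol under non-acidic conditions that spare the ionisable tertiary alcohol and the triene.

Step 12
Reactants: 19 N-deoxymilitarinone A
Product: 21 militarinone A, via N-benzoyloxy pyridone 20 (not isolated)
Conditions: KN(SiMe3)2 (2.05 equiv), THF–DMPU, −78 °C; (PhCO2)2 (1.05 equiv), −78 → −20 °C, dark; then MeOH, K2CO3 (cat.), 0 °C; dilute HCl to pH 4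
Reagents that add atoms: dibenzoyl peroxide, O=C(OOC(=O)c1ccccc1)c1ccccc1
Why: Proposed new method: the dipotassium salt of 19 (acyl-enolate at O4 plus pyridonate) should attack the weak O–O bond of dibenzoyl peroxide through its most nucleophilic centre, the ring nitrogen (the N-selectivity seen in alkylation of alkali pyridonates), in an SN2-at-oxygen step that expels benzoate and gives the N-benzoyloxy pyridone 20, an active ester that methanol cleaves in the same flask to the N-hydroxy pyridone; the two alcohols stay protonated (far less acidic than N–H), C3 and C5 carry no hydrogen, and the peroxide does not epoxidise the triene at low temperature; the closest known reaction types are the electrophilic benzoyloxylation of amines and of enolates with dibenzoyl peroxide and the oxidation of O-silylated 2-pyridones to N-hydroxy pyridones with peroxo-molybdenum reagents.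

## Compound list

1 | meso-2,4-dimethylglutaric anhydride, (3R,5S)-3,5-dimethyloxane-2,6-dione | O=C1[C@@H](C)C[C@@H](C)C(=O)O1 | starting material
2 | (2S,4R)-5-methoxy-2,4-dimethyl-5-oxopentanoic acid | OC(=O)[C@@H](C)C[C@@H](C)C(=O)OC | intermediate
3 | methyl (2R,4S)-5-hydroxy-2,4-dimethylpentanoate | OC[C@@H](C)C[C@@H](C)C(=O)OC | intermediate
4 | methyl (2R,4S)-2,4-dimethyl-5-[(4-methylbenzenesulfonyl)oxy]pentanoate | Cc1ccc(cc1)S(=O)(=O)OC[C@@H](C)C[C@@H](C)C(=O)OC | intermediate
5 | methyl (2R,4R)-2,4-dimethylhexanoate | CC[C@@H](C)C[C@@H](C)C(=O)OC | intermediate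
6 | 2-(triphenylphosphoranylidene)propanal | CC(C=O)=P(c1ccccc1)(c1ccccc1)c1ccccc1 | starting material
7 | (2R,4R)-2,4-dimethylhexanal | CC[C@@H](C)C[C@@H](C)C=O | intermediate
8 | (2E,4R,6R)-2,4,6-trimethyloct-2-enal | CC[C@@H](C)C[C@@H](C)/C=C(C)/C=O | intermediate
9 | triethyl 4-phosphonocrotonate, ethyl (2E)-4-(diethoxyphosphoryl)but-2-enoate | CCOC(=O)/C=C/CP(=O)(OCC)OCC | starting material
10 | ethyl (2E,4E,6E,8R,10R)-6,8,10-trimethyldodeca-2,4,6-trienoate | CC[C@@H](C)C[C@@H](C)/C=C(C)/C=C/C=C/C(=O)OCC | intermediate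
11 | (2E,4E,6E,8R,10R)-N-methoxy-N,6,8,10-tetramethyldodeca-2,4,6-trienamide | CC[C@@H](C)C[C@@H](C)/C=C(C)/C=C/C=C/C(=O)N(C)OC | intermediate
12 | 5-bromo-2,4-dichloropyridine | Clc1cc(Cl)c(Br)cn1 | starting material
13 | 5-bromo-2,4-bis[2-(trimethylsilyl)ethoxy]pyridine | C[Si](C)(C)CCOc1cc(OCC[Si](C)(C)C)c(Br)cn1 | intermediate
14 | 4-[(tert-butyldimethylsilyl)oxy]cyclohexan-1-one | CC(C)(C)[Si](C)(C)OC1CCC(=O)CC1 | starting material
15 | 5-lithio-2,4-bis[2-(trimethylsilyl)ethoxy]pyridine | [Li]c1cnc(OCC[Si](C)(C)C)cc1OCC[Si](C)(C)C | intermediate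
16 | 5-[cis-4-(tert-butyldimethylsilyloxy)-1-hydroxycyclohexyl]-2,4-bis[2-(trimethylsilyl)ethoxy]pyridine (tertiary OH cis to OTBS, pyridyl trans to OTBS) | C[Si](C)(C)CCOc1cc(OCC[Si](C)(C)C)c(cn1)[C@]1(O)CC[C@@H](O[Si](C)(C)C(C)(C)C)CC1 | intermediate
17 | 3-lithio-5-[cis-4-(tert-butyldimethylsilyloxy)-1-(lithiooxy)cyclohexyl]-2,4-bis[2-(trimethylsilyl)ethoxy]pyridine | [Li]c1c(OCC[Si](C)(C)C)c([C@]2(O[Li])CC[C@@H](O[Si](C)(C)C(C)(C)C)CC2)cnc1OCC[Si](C)(C)C | intermediate
18 | (2E,4E,6E,8R,10R)-1-{5-[cis-4-(tert-butyldimethylsilyloxy)-1-hydroxycyclohexyl]-2,4-bis[2-(trimethylsilyl)ethoxy]pyridin-3-yl}-6,8,10-trimethyldodeca-2,4,6-trien-1-one | CC[C@@H](C)C[C@@H](C)/C=C(C)/C=C/C=C/C(=O)c1c(OCC[Si](C)(C)C)c([C@]2(O)CC[C@@H](O[Si](C)(C)C(C)(C)C)CC2)cnc1OCC[Si](C)(C)C | intermediate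
19 | N-deoxymilitarinone A, 5-(cis-1,4-dihydroxycyclohexyl)-4-hydroxy-3-[(2E,4E,6E,8R,10R)-6,8,10-trimethyldodeca-2,4,6-trienoyl]pyridin-2(1H)-one | CC[C@@H](C)C[C@@H](C)/C=C(C)/C=C/C=C/C(=O)c1c(O)c([C@]2(O)CC[C@@H](O)CC2)c[nH]c1=O | intermediate
20 | 1-(benzoyloxy)-5-(cis-1,4-dihydroxycyclohexyl)-4-hydroxy-3-[(2E,4E,6E,8R,10R)-6,8,10-trimethyldodeca-2,4,6-trienoyl]pyridin-2(1H)-one | CC[C@@H](C)C[C@@H](C)/C=C(C)/C=C/C=C/C(=O)c1c(O)c([C@]2(O)CC[C@@H](O)CC2)cn(OC(=O)c2ccccc2)c1=O | intermediate
21 | militarinone A, 1,4-dihydroxy-5-(cis-1,4-dihydroxycyclohexyl)-3-[(2E,4E,6E,8R,10R)-6,8,10-trimethyldodeca-2,4,6-trienoyl]pyridin-2(1H)-one | CC[C@@H](C)C[C@@H](C)/C=C(C)/C=C/C=C/C(=O)c1c(O)c([C@]2(O)CC[C@@H](O)CC2)cn(O)c1=O | target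

## Step count and risks

Total step count: 12. Longest linear sequence: 10 steps (steps 1–7, then 10–12); the core branch is steps 8–9.

The three steps most likely to fail:

**Step 12 (proposed new N–O bond formation).** Risks are attack through oxygen instead of nitrogen, electron transfer from the dianion to the peroxide, and benzoyl transfer. The fallback uses known chemistry and puts the N–O bond in by pyridine N-oxidation before the polyene exists. It sets out from 16 (and from 8 for the chain) and comes back at 21. Compound 16 is lithiated at C3 as in step 10 and quenched with N-methoxy-N-methylacetamide to give the methyl ketone F1. 3-Chloroperbenzoic acid (NaHCO3, CH2Cl2) then oxidises the ring nitrogen to the pyridine N-oxide F2. Enal 8 is extended with (triphenylphosphoranylidene)acetaldehyde to the dienal F3. The lithium enolate of F2 (LiN(SiMe3)2, 2.1 equiv, THF, −78 °C) adds to F3 to give the aldol F4, which is dehydrated (MsCl, Et3N, then DBU) to the trienone N-oxide F5. Bu4NF removes the two 2-(trimethylsilyl)ethyl groups and the TBS ether, and the freed 2-hydroxypyridine N-oxide is the 1-hydroxy-2-pyridone tautomer, 21.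

**Step 9 (facial selectivity of the aryllithium addition).** The cis-diol may form with poor selectivity. The fallback sets the secondary carbinol by hydride delivery instead; it sets out from 13 and comes back at 16. Aryllithium 15, made as in step 9, is added to excess cyclohexane-1,4-dione (THF, −78 °C) to give the hydroxy ketone F6. NaBH4 (MeOH, −40 °C) attacks the chair with equatorial pyridyl axially, so the new hydroxyl is equatorial and trans to the pyridyl group, giving the cis-1,4-diol F7. TBSCl with imidazole silylates only the secondary hydroxyl and returns 16.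

**Step 10 (C3 lithiation and acylation with the trienyl Weinreb amide).** Risks are incomplete lithiation and deprotonation of the polyene amide instead of addition. The fallback is aldehyde addition followed by oxidation; it sets out from 11 and 17 and comes back at 18. i-Bu2AlH (THF, −78 °C) reduces 11 to the trienal F8. The dilithio species 17 adds to F8 to give the carbinol F9. MnO2 (CH2Cl2) oxidises this doubly activated secondary carbinol, leaving the tertiary alcohol alone, to give 18.

Further compounds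
F1 | step 12 | 1-{5-[cis-4-(tert-butyldimethylsilyloxy)-1-hydroxycyclohexyl]-2,4-bis[2-(trimethylsilyl)ethoxy]pyridin-3-yl}ethan-1-one | CC(=O)c1c(OCC[Si](C)(C)C)c([C@]2(O)CC[C@@H](O[Si](C)(C)C(C)(C)C)CC2)cnc1OCC[Si](C)(C)C
F2 | step 12 | 3-acetyl-5-[cis-4-(tert-butyldimethylsilyloxy)-1-hydroxycyclohexyl]-2,4-bis[2-(trimethylsilyl)ethoxy]pyridine 1-oxide | CC(=O)c1c(OCC[Si](C)(C)C)c([C@]2(O)CC[C@@H](O[Si](C)(C)C(C)(C)C)CC2)c[n+]([O-])c1OCC[Si](C)(C)C
F3 | step 12 | (2E,4E,6R,8R)-4,6,8-trimethyldeca-2,4-dienal | CC[C@@H](C)C[C@@H](C)/C=C(C)/C=C/C=O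
F4 | step 12 | 5-[cis-4-(tert-butyldimethylsilyloxy)-1-hydroxycyclohexyl]-3-[(4E,6E,8R,10R)-3-hydroxy-6,8,10-trimethyldodeca-4,6-dienoyl]-2,4-bis[2-(trimethylsilyl)ethoxy]pyridine 1-oxide (carbinol epimers) | CC[C@@H](C)C[C@@H](C)/C=C(C)/C=C/C(O)CC(=O)c1c(OCC[Si](C)(C)C)c([C@]2(O)CC[C@@H](O[Si](C)(C)C(C)(C)C)CC2)c[n+]([O-])c1OCC[Si](C)(C)C
F5 | step 12 | 5-[cis-4-(tert-butyldimethylsilyloxy)-1-hydroxycyclohexyl]-3-[(2E,4E,6E,8R,10R)-6,8,10-trimethyldodeca-2,4,6-trienoyl]-2,4-bis[2-(trimethylsilyl)ethoxy]pyridine 1-oxide | CC[C@@H](C)C[C@@H](C)/C=C(C)/C=C/C=C/C(=O)c1c(OCC[Si](C)(C)C)c([C@]2(O)CC[C@@H](O[Si](C)(C)C(C)(C)C)CC2)c[n+]([O-])c1OCC[Si](C)(C)C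
F6 | step 9 | 4-{4,6-bis[2-(trimethylsilyl)ethoxy]pyridin-3-yl}-4-hydroxycyclohexan-1-one | C[Si](C)(C)CCOc1cc(OCC[Si](C)(C)C)c(cn1)C1(O)CCC(=O)CC1
F7 | step 9 | cis-1-{4,6-bis[2-(trimethylsilyl)ethoxy]pyridin-3-yl}cyclohexane-1,4-diol | C[Si](C)(C)CCOc1cc(OCC[Si](C)(C)C)c(cn1)[C@]1(O)CC[C@@H](O)CC1
F8 | step 10 | (2E,4E,6E,8R,10R)-6,8,10-trimethyldodeca-2,4,6-trienal | CC[C@@H](C)C[C@@H](C)/C=C(C)/C=C/C=C/C=O
F9 | step 10 | (2E,4E,6E,8R,10R)-1-{5-[cis-4-(tert-butyldimethylsilyloxy)-1-hydroxycyclohexyl]-2,4-bis[2-(trimethylsilyl)ethoxy]pyridin-3-yl}-6,8,10-trimethyldodeca-2,4,6-trien-1-ol (carbinol epimers) | CC[C@@H](C)C[C@@H](C)/C=C(C)/C=C/C=C/C(O)c1c(OCC[Si](C)(C)C)c([C@]2(O)CC[C@@H](O[Si](C)(C)C(C)(C)C)CC2)cnc1OCC[Si](C)(C)C
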